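The route rests on ring B. C7 is a ketoside-type carbon, bound to the ring oxygen, a methyl group and ring A, and it sits next to the carbinol carbon C8, so the C7–CH3 and C8–O bonds are cut together. In the forward sense one operation adds both bonds across a C7=C8 enol ether: epoxidation on the face away from the C10 bromine, then opening at C7 by a methyl nucleophile with inversion. This sets C7 and C8 from C10. The precursor is a (3R)-3-bromo-2,2-dimethyl-3,4-dihydro-2H-pyran that carries an achiral, ketal-protected 4-oxocyclohexyl group on its enol ether carbon. Ring A is desymmetrised and halogenated afterwards.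

Key step: step 6

Numbering: caespitol numbering is used. Ring A is C1–C6, where C6 bears ring B, C2 bears bromine, and C3 bears methyl and chlorine. Ring B is O, C7, C8, C9, C10, C11.

Assumption: the chiral lithium amide is taken to distinguish the two axial α-protons of 12 in the sense established for 4-tert-butylcyclohexanone. If 12 responds in the opposite sense, the (S,S)-amide is used.

Step 1
Reactants: 1 ethyl 1,4-dioxaspiro[4.5]decane-8-carboxylate
Product: 2 N-methoxy-N-methyl-1,4-dioxaspiro[4.5]decane-8-carboxamide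
Conditions: MeNH(OMe)·HCl, iPrMgCl, THF, −20 → 0 °C; aq. NH4Cl
Reagents that add atoms: N,O-dimethylhydroxylamine hydrochloride, CNOC.Cl
Why: Weinreb amide formation by aminolysis of the ester with the magnesium amide made in the flask, in a basic medium that leaves the ketal intact and touches no stereocenter.

Step 2
Reactants: 3 5-bromo-2-methylpent-2-ene; 2 N-methoxy-N-methyl-1,4-dioxaspiro[4.5]decane-8-carboxamide
Product: 5 1-(1,4-dioxaspiro[4.5]decan-8-yl)-5-methylhex-4-en-1-one, via homoprenyl Grignard reagent 4 (not isolated)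
Conditions: Mg, THF, rt → 40 °C; then 2, THF, 0 °C; aq. NH4Cl
Reagents that add atoms: none
Why: Weinreb ketone synthesis, in which the primary Grignard reagent adds only once because the magnesium chelate survives until the quench, so the C7–C8 bond forms without over-addition.

Step 3
Reactants: 5 1-(1,4-dioxaspiro[4.5]decan-8-yl)-5-methylhex-4-en-1-one
Product: 6 3-[(2S)-3,3-dimethyloxiran-2-yl]-1-(1,4-dioxaspiro[4.5]decan-8-yl)propan-1-one
Conditions: 1,2:4,5-di-O-isopropylidene-β-L-erythro-2,3-hexodiulo-2,6-pyranose (30 mol %), KHSO5 (as 2KHSO5·KHSO4·K2SO4), K2CO3, Bu4NHSO4, MeCN–CH2(OMe)2–aq. Na2B4O7 buffer, 0 °C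
Reagents that add atoms: potassium peroxymonosulfate KHSO5, [K+].[O-]S(=O)(=O)OO
Why: Shi epoxidation, in which the chiral dioxirane oxidises the trisubstituted C10=C11 alkene through a spiro transition state, and the L-series ketone is chosen because it should give the (10S)-oxirane while ketone and ketal stay untouched in the buffered medium.

Step 4
Reactants: 6 3-[(2S)-3,3-dimethyloxiran-2-yl]-1-(1,4-dioxaspiro[4.5]decan-8-yl)propan-1-one
Product: 7 (4R)-4-bromo-1-(1,4-dioxaspiro[4.5]decan-8-yl)-5-hydroxy-5-methylhexan-1-one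
Conditions: Li2NiBr4 (THF solution), THF, 0 °C → rt; pH 7 phosphate buffer
Reagents that add atoms: dilithium tetrabromonickelate Li2NiBr4, [Li+].[Li+].[Ni+2].[Br-].[Br-].[Br-].[Br-]
Why: SN2 opening of a trisubstituted epoxide by soft, nearly neutral bromide at the less substituted carbon C10, whose inversion turns the (10S) C–O bond into the (10R) C–Br bond and frees the tertiary C11 hydroxyl group.

Step 5
Reactants: 7 (4R)-4-bromo-1-(1,4-dioxaspiro[4.5]decan-8-yl)-5-hydroxy-5-methylhexan-1-one
Product: 9 (3R)-3-bromo-2,2-dimethyl-6-(1,4-dioxaspiro[4.5]decan-8-yl)-3,4-dihydro-2H-pyran, via ring B lactol 8 (not isolated)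
Conditions: pyridinium p-toluenesulfonate (cat.), 4 Å molecular sieves, toluene, 90 °C; Et3N
Reagents that add atoms: none
Why: Acid-catalysed cyclodehydration of a δ-hydroxy ketone (6-exo-trig hemiketalisation, then loss of water through the oxocarbenium ion), which should settle on the endocyclic C7=C8 enol ether because the alternative C6=C7 double bond would be exocyclic to both six-membered rings, with C10 untouched.

Step 6
Reactants: 9 (3R)-3-bromo-2,2-dimethyl-6-(1,4-dioxaspiro[4.5]decan-8-yl)-3,4-dihydro-2H-pyran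
Product: 11 (2R,3R,5R)-5-bromo-2,6,6-trimethyl-2-(1,4-dioxaspiro[4.5]decan-8-yl)oxan-3-ol, via C7–C8 oxirane 10 (not isolated)
Conditions: dimethyldioxirane (acetone solution), CH2Cl2, 4 Å molecular sieves, −78 → 0 °C; evaporate; Me2CuLi (MeLi, CuI), Et2O, −78 → −30 °C; aq. NH4Cl
Reagents that add atoms: dimethyldioxirane, CC1(C)OO1; lithium dimethylcuprate (from MeLi and CuI), [Li+].C[Cu-]C
Why: Dimethyldioxirane transfers oxygen in a concerted spiro transition state to the electron-rich C7=C8 enol ether to give the anhydro-ketose-type oxirane 10, and lithium-assisted loosening of its acetal-like C7–O bond lets the cuprate deliver methyl to C7 from the rear, so C8–O and C7–CH3 form across the former double bond and no ring of the product is closed. The closest known reaction type is the epoxidation of glycals and related cyclic enol ethers followed by opening with organocuprates or Grignard reagents to give trans C-glycosides and C-ketosides. C8 is set by the face of epoxidation: in the half-chair with C10–Br pseudo-equatorial, the pseudo-axial C11 methyl group covers the face on which the bromine lies, so oxygen should arrive on the opposite face. C7 is set by inversion, a trans-diaxial opening that leads directly to the chair with CH3 and C8–O axial and with bromine and ring A equatorial. The step needs three things: attack at C7 only, which the ring oxygen secures by carrying the developing positive charge; anti rather than syn delivery, which is why Me3Al is avoided, since aluminium bound to the oxirane oxygen hands its methyl to the same face; and survival of the C10 bromide, which is secondary, neopentyl-like and should be inert to the cuprate at low temperature.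

Step 7
Reactants: 11 (2R,3R,5R)-5-bromo-2,6,6-trimethyl-2-(1,4-dioxaspiro[4.5]decan-8-yl)oxan-3-ol
Product: 12 4-[(2R,3R,5R)-5-bromo-3-hydroxy-2,6,6-trimethyloxan-2-yl]cyclohexan-1-one
Conditions: 1 M HCl, THF, rt
Reagents that add atoms: water, O
Why: Acid-catalysed ketal hydrolysis, under which the ring B ether (deactivated by the neighbouring C8–O and C10–Br bonds) and the secondary bromide should be stable.

Step 8
Reactants: 12 4-[(2R,3R,5R)-5-bromo-3-hydroxy-2,6,6-trimethyloxan-2-yl]cyclohexan-1-one
Product: 14 [(4S)-4-[(2R,3R,5R)-5-bromo-2,6,6-trimethyl-3-(trimethylsilyloxy)oxan-2-yl]cyclohex-1-en-1-yl]oxy-trimethylsilane, via dilithium alkoxide enolate 13 (not isolated)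
Conditions: lithium (R,R)-bis(1-phenylethyl)amide (2.3 equiv, from the amine hydrochloride and n-BuLi, LiCl present), Me3SiCl, THF, −100 → −78 °C, then rt; Et3N, aq. NaHCO3
Reagents that add atoms: chlorotrimethylsilane, C[Si](C)(C)Cl
Why: Desymmetrising deprotonation of a conformationally locked 4-substituted cyclohexanone by a C2-symmetric chiral lithium amide with in situ silyl quench, in which the first equivalent turns C8–OH into an alkoxide that is silylated as transient protection and the second removes the axial C2 proton rather than the C4 proton, so C6 becomes S under reagent control and the minor C6 epimer is a separable diastereomer.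

Step 9
Reactants: 14 [(4S)-4-[(2R,3R,5R)-5-bromo-2,6,6-trimethyl-3-(trimethylsilyloxy)oxan-2-yl]cyclohex-1-en-1-yl]oxy-trimethylsilane
Product: 17 (2S,4S)-2-bromo-4-[(2R,3R,5R)-5-bromo-3-hydroxy-2,6,6-trimethyloxan-2-yl]cyclohexan-1-one, via silylated axial bromo ketone 15 (not isolated), via axial bromo ketone 16 (not isolated)
Conditions: NBS, THF, −78 °C; 1 M HCl, THF, 0 °C; LiBr, MeCN, rt → 40 °C; chromatography, recovered axial epimer re-equilibrated
Reagents that add atoms: N-bromosuccinimide, O=C1CCC(=O)N1Br; lithium bromide, [Li+].[Br-]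
Why: Electrophilic α-bromination of a silyl enol ether places bromine axially at C2 under stereoelectronic control, and degenerate SN2 exchange with bromide in a polar solvent then equilibrates C2 without moving the halogen to C4, the more polar equatorial (2S) epimer being favoured by acetonitrile and separated by chromatography.

Step 10
Reactants: 17 (2S,4S)-2-bromo-4-[(2R,3R,5R)-5-bromo-3-hydroxy-2,6,6-trimethyloxan-2-yl]cyclohexan-1-one
Product: 18 (1S,2S,4S)-2-bromo-4-[(2R,3R,5R)-5-bromo-3-hydroxy-2,6,6-trimethyloxan-2-yl]-1-methylcyclohexan-1-ol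
Conditions: Me3Al (5 equiv), toluene, −78 → 0 °C; aq. potassium sodium tartrate
Reagents that add atoms: trimethylaluminium, C[Al](C)C
Why: 1,2-Addition of excess Me3Al in a hydrocarbon solvent, the regime in which a second aluminium centre assists a six-centre transfer and cyclohexanones are attacked axially, so methyl should enter C3 axially (3S, hydroxyl equatorial and trans to bromine) while the non-basic reagent avoids enolisation, halogen–metal exchange and epoxide closure.

Step 11
Reactants: 18 (1S,2S,4S)-2-bromo-4-[(2R,3R,5R)-5-bromo-3-hydroxy-2,6,6-trimethyloxan-2-yl]-1-methylcyclohexan-1-ol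
Product: 19 [(2R,3R,5R)-5-bromo-2-[(1S,3S,4S)-3-bromo-4-hydroxy-4-methylcyclohexyl]-2,6,6-trimethyloxan-3-yl] acetate
Conditions: Ac2O, pyridine, 4-(dimethylamino)pyridine (cat.), CH2Cl2, 0 °C → rt
Reagents that add atoms: acetic anhydride, CC(=O)OC(C)=O
Why: Chemoselective acylation in which the secondary C8 alcohol is esterified while the tertiary C3 alcohol next to CHBr should react far more slowly, with no stereocenter affected.

Step 12
Reactants: 19 [(2R,3R,5R)-5-bromo-2-[(1S,3S,4S)-3-bromo-4-hydroxy-4-methylcyclohexyl]-2,6,6-trimethyloxan-3-yl] acetate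
Product: 21 8-acetylcaespitol, via tertiary chlorosulfite 20 (not isolated)
Conditions: SOCl2, CH2Cl2, −20 °C → rt
Reagents that add atoms: thionyl chloride, O=S(Cl)Cl
Why: Deoxychlorination of a tertiary alcohol through its chlorosulfite, whose ionisation gives a cation that the C2 bromine on the upper face bridges as a bromonium ion (neighbouring-group participation), so chloride returning from the side of the departing group should bind C3 on the lower face with overall retention and give the trans-diequatorial bromochloride.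

Compound list
1 | ethyl 1,4-dioxaspiro[4.5]decane-8-carboxylate | CCOC(=O)C1CCC2(CC1)OCCO2 | starting material
2 | N-methoxy-N-methyl-1,4-dioxaspiro[4.5]decane-8-carboxamide | CON(C)C(=O)C1CCC2(CC1)OCCO2 | intermediate
3 | 5-bromo-2-methylpent-2-ene | CC(C)=CCCBr | starting material
4 | (4-methylpent-3-en-1-yl)magnesium bromide | CC(C)=CCC[Mg]Br | intermediate
5 | 1-(1,4-dioxaspiro[4.5]decan-8-yl)-5-methylhex-4-en-1-one | CC(C)=CCCC(=O)C1CCC2(CC1)OCCO2 | intermediate
6 | 3-[(2S)-3,3-dimethyloxiran-2-yl]-1-(1,4-dioxaspiro[4.5]decan-8-yl)propan-1-one | CC1(C)O[C@H]1CCC(=O)C1CCC2(CC1)OCCO2 | intermediate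
7 | (4R)-4-bromo-1-(1,4-dioxaspiro[4.5]decan-8-yl)-5-hydroxy-5-methylhexan-1-one | O=C(CC[C@@H](Br)C(C)(C)O)C1CCC2(CC1)OCCO2 | intermediate
8 | (5R)-5-bromo-2-(1,4-dioxaspiro[4.5]decan-8-yl)-6,6-dimethyloxan-2-ol (lactol, both C7 epimers) | OC1(CC[C@@H](Br)C(C)(C)O1)C1CCC2(CC1)OCCO2 | intermediate
9 | (3R)-3-bromo-2,2-dimethyl-6-(1,4-dioxaspiro[4.5]decan-8-yl)-3,4-dihydro-2H-pyran | C1(=CC[C@@H](Br)C(C)(C)O1)C1CCC2(CC1)OCCO2 | intermediate
10 | (1S,4R,6R)-4-bromo-3,3-dimethyl-1-(1,4-dioxaspiro[4.5]decan-8-yl)-2,7-dioxabicyclo[4.1.0]heptane (oxirane anti to bromine) | O1[C@@H]2C[C@@H](Br)C(C)(C)O[C@]12C1CCC3(CC1)OCCO3 | intermediate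
11 | (2R,3R,5R)-5-bromo-2,6,6-trimethyl-2-(1,4-dioxaspiro[4.5]decan-8-yl)oxan-3-ol | O[C@@H]1C[C@@H](Br)C(C)(C)O[C@]1(C)C1CCC2(CC1)OCCO2 | intermediate
12 | 4-[(2R,3R,5R)-5-bromo-3-hydroxy-2,6,6-trimethyloxan-2-yl]cyclohexan-1-one | O[C@@H]1C[C@@H](Br)C(C)(C)O[C@]1(C)C1CCC(=O)CC1 | intermediate
13 | dilithium C8 alkoxide C2=C3 enolate of 12, (6S) | [Li]O[C@@H]1C[C@@H](Br)C(C)(C)O[C@]1(C)[C@H]1CCC(O[Li])=CC1 | intermediate
14 | [(4S)-4-[(2R,3R,5R)-5-bromo-2,6,6-trimethyl-3-(trimethylsilyloxy)oxan-2-yl]cyclohex-1-en-1-yl]oxy-trimethylsilane | C[Si](C)(C)O[C@@H]1C[C@@H](Br)C(C)(C)O[C@]1(C)[C@H]1CCC(O[Si](C)(C)C)=CC1 | intermediate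
15 | (2R,4S)-2-bromo-4-[(2R,3R,5R)-5-bromo-2,6,6-trimethyl-3-(trimethylsilyloxy)oxan-2-yl]cyclohexan-1-one (C2–Br axial) | C[Si](C)(C)O[C@@H]1C[C@@H](Br)C(C)(C)O[C@]1(C)[C@H]1CCC(=O)[C@H](Br)C1 | intermediate
16 | (2R,4S)-2-bromo-4-[(2R,3R,5R)-5-bromo-3-hydroxy-2,6,6-trimethyloxan-2-yl]cyclohexan-1-one (C2–Br axial) | O[C@@H]1C[C@@H](Br)C(C)(C)O[C@]1(C)[C@H]1CCC(=O)[C@H](Br)C1 | intermediate
17 | (2S,4S)-2-bromo-4-[(2R,3R,5R)-5-bromo-3-hydroxy-2,6,6-trimethyloxan-2-yl]cyclohexan-1-one (C2–Br equatorial) | O[C@@H]1C[C@@H](Br)C(C)(C)O[C@]1(C)[C@H]1CCC(=O)[C@@H](Br)C1 | intermediate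
18 | (1S,2S,4S)-2-bromo-4-[(2R,3R,5R)-5-bromo-3-hydroxy-2,6,6-trimethyloxan-2-yl]-1-methylcyclohexan-1-ol | O[C@@H]1C[C@@H](Br)C(C)(C)O[C@]1(C)[C@H]1CC[C@](C)(O)[C@@H](Br)C1 | intermediate
19 | [(2R,3R,5R)-5-bromo-2-[(1S,3S,4S)-3-bromo-4-hydroxy-4-methylcyclohexyl]-2,6,6-trimethyloxan-3-yl] acetate | CC(=O)O[C@@H]1C[C@@H](Br)C(C)(C)O[C@]1(C)[C@H]1CC[C@](C)(O)[C@@H](Br)C1 | intermediate
20 | C3 chlorosulfite of 19 | CC(=O)O[C@@H]1C[C@@H](Br)C(C)(C)O[C@]1(C)[C@H]1CC[C@](C)(OS(=O)Cl)[C@@H](Br)C1 | intermediate
21 | 8-acetylcaespitol, [(2R,3R,5R)-5-bromo-2-[(1S,3S,4S)-3-bromo-4-chloro-4-methylcyclohexyl]-2,6,6-trimethyloxan-3-yl] acetate | CC(=O)O[C@@H]1C[C@@H](Br)C(C)(C)O[C@]1(C)[C@H]1CC[C@](C)(Cl)[C@@H](Br)C1 | target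

Total step count: 12
Longest linear sequence: 12 steps (from 1)

Steps most likely to fail

**Step 6.** Several things may go wrong.
- The oxirane may ionise fully, after which methyl is transferred on the face of the C8 oxygen.
- Proton loss from C6, or a hydride shift from C8 to C7, may take the place of C–C bond formation.
- The labile oxirane may hydrolyse.

The fallback sets out from 10 (made from 9 as in step 6) and returns at 11. It forms the two bonds in separate operations under neighbouring-group control. Thiophenol opens 10 at C7 to the phenyl thioketoside F1. Ac2O in pyridine converts it into the C8 acetate F2, and mCPBA oxidises sulfur to give the sulfone F3. Me3Al in CH2Cl2 at −78 °C then expels the sulfinate. The C8 acetate closes onto C7 from the lower face as a dioxolenium ion, so methyl can enter only from the upper face. This joins the 1,2-trans rule of acyl-assisted glycosylation to the known exchange of a ketal-carbon sulfone for methyl, and it should give the C8 acetate of the methylated pyran F4. K2CO3 in MeOH then releases 11.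

**Step 12.** Possible failures are elimination from the tertiary cation, slow ionisation next to the C–Br bond, chloride entry at C2 or on the upper face of C3, and loss of Br+ from the bridged ion.

The fallback sets out from 14 and returns at 21. It reaches the bromochloride through its diaxial positional isomer, every step of which follows the trans-diaxial preference of the ring.
- N-Chlorosuccinimide in THF, followed by dilute HCl, gives the axial chloro ketone F5, which needs no epimerisation.
- Excess Me3Al in toluene adds methyl anti to the axial chlorine and gives the chlorohydrin F6.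
- Ac2O in pyridine gives the C8 acetate F7.
- HBr in AcOH–CH2Cl2 at 0 °C replaces the tertiary hydroxyl group, with bromide attacking the cation axially and anti to chlorine, to give the diaxial 2-chloro-3-bromo isomer F8.
- Heating F8 in toluene or chlorobenzene should trigger the diaxial-to-diequatorial rearrangement of vicinal dihalides. In it the two halogens exchange carbons, each staying on its own face, which places bromine equatorial at C2 and chlorine equatorial at C3 as in 21.

**Step 9.** Possible failures are an epimer equilibrium that does not lean far enough toward the equatorial bromide, sluggish bromide exchange, dehydrobromination, and migration of bromine to C4 by debromination and rebromination if acid builds up.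

The fallback sets out from 16 (isolated after the acid work-up) and returns at 17. It replaces equilibration by kinetic stereoelectronic control. Me3SiOTf and Et3N in CH2Cl2 convert 16 into the bis-silylated 2-bromo enol silane F9. Buffered fluoride (Bu4NF–AcOH, THF, −78 °C) then releases the bromo enolate, which should be protonated axially at C2. This pushes bromine into the equatorial position and frees C8–OH at the same time.

Further compounds
F1 | step 6 | (2S,3R,5R)-5-bromo-6,6-dimethyl-2-(phenylsulfanyl)-2-(1,4-dioxaspiro[4.5]decan-8-yl)oxan-3-ol | O[C@@H]1C[C@@H](Br)C(C)(C)O[C@]1(Sc1ccccc1)C1CCC2(CC1)OCCO2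
F2 | step 6 | [(2S,3R,5R)-5-bromo-6,6-dimethyl-2-(phenylsulfanyl)-2-(1,4-dioxaspiro[4.5]decan-8-yl)oxan-3-yl] acetate | CC(=O)O[C@@H]1C[C@@H](Br)C(C)(C)O[C@]1(Sc1ccccc1)C1CCC2(CC1)OCCO2
F3 | step 6 | [(2S,3R,5R)-2-(benzenesulfonyl)-5-bromo-6,6-dimethyl-2-(1,4-dioxaspiro[4.5]decan-8-yl)oxan-3-yl] acetate | CC(=O)O[C@@H]1C[C@@H](Br)C(C)(C)O[C@]1(S(=O)(=O)c1ccccc1)C1CCC2(CC1)OCCO2
F4 | step 6 | [(2R,3R,5R)-5-bromo-2,6,6-trimethyl-2-(1,4-dioxaspiro[4.5]decan-8-yl)oxan-3-yl] acetate | CC(=O)O[C@@H]1C[C@@H](Br)C(C)(C)O[C@]1(C)C1CCC2(CC1)OCCO2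
F5 | step 12 | (2R,4S)-2-chloro-4-[(2R,3R,5R)-5-bromo-3-hydroxy-2,6,6-trimethyloxan-2-yl]cyclohexan-1-one (C2–Cl axial) | O[C@@H]1C[C@@H](Br)C(C)(C)O[C@]1(C)[C@H]1CCC(=O)[C@H](Cl)C1
F6 | step 12 | (1S,2R,4S)-2-chloro-4-[(2R,3R,5R)-5-bromo-3-hydroxy-2,6,6-trimethyloxan-2-yl]-1-methylcyclohexan-1-ol | O[C@@H]1C[C@@H](Br)C(C)(C)O[C@]1(C)[C@H]1CC[C@](C)(O)[C@H](Cl)C1
F7 | step 12 | [(2R,3R,5R)-5-bromo-2-[(1S,3R,4S)-3-chloro-4-hydroxy-4-methylcyclohexyl]-2,6,6-trimethyloxan-3-yl] acetate | CC(=O)O[C@@H]1C[C@@H](Br)C(C)(C)O[C@]1(C)[C@H]1CC[C@](C)(O)[C@H](Cl)C1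
F8 | step 12 | [(2R,3R,5R)-5-bromo-2-[(1S,3R,4R)-4-bromo-3-chloro-4-methylcyclohexyl]-2,6,6-trimethyloxan-3-yl] acetate (both ring A halogens axial) | CC(=O)O[C@@H]1C[C@@H](Br)C(C)(C)O[C@]1(C)[C@H]1CC[C@@](C)(Br)[C@H](Cl)C1
F9 | step 9 | [(4S)-2-bromo-4-[(2R,3R,5R)-5-bromo-2,6,6-trimethyl-3-(trimethylsilyloxy)oxan-2-yl]cyclohex-1-en-1-yl]oxy-trimethylsilane | C[Si](C)(C)O[C@@H]1C[C@@H](Br)C(C)(C)O[C@]1(C)[C@H]1CCC(O[Si](C)(C)C)=C(Br)C1
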